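## Analysis of the target

The target 14 is an open-chain butane-1,4-dione. C1 and C4 are carbonyl carbons, each bound to a 2,4-dihydroxyphenyl ring, and C2 and C3 each carry a 4-hydroxybenzyl group, so the constitution consists of two identical halves joined at the C2–C3 bond. C2 and C3 are the only stereocentres. The SMILES string gives them opposite descriptors (2S,3R) with identical substituent sets, so 14 is the achiral meso diastereomer and only the relative configuration has to be secured. Both stereocentres are α to an aryl ketone and can epimerize to the racemic diastereomer through enolization; the 1,4-diketone can cyclodehydrate to a furan under strong acid; and the six phenols, above all the para-hydroxybenzyl units, are sensitive to oxidants. The difficulty is therefore to join two tertiary carbons in the meso sense in a chain where no ring enforces it, and to finish without strong base, strong acid or a hydride-abstracting oxidant. The strategy rests on the two 4-hydroxybenzyl groups: the benzylic CH2 sits on ring carbon 1 and the hydroxyl on ring carbon 4, which is the pattern of a 4-substituted cyclohex-2-enone after loss of H2. Such an enone is the annulation product of a CH2–CHO terminus and a four-carbon enone, so both phenol rings can be grown late from a symmetric dialdehyde.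

## Retrosynthetic reasoning

14 to 13. The four resorcinol hydroxyls are released last, from the tetrabenzyl ether 13, by cutting four O–CH2Ph bonds. Benzyl is preferred to methyl because hydrogenolysis is neutral. A Lewis-acidic ether cleavage would expose the 1,4-diketone and its two enolizable centres to conditions that favour cyclodehydration and epimerization. The forward step must leave the two electron-rich, ortho-oxygenated aryl ketones unreduced.

13 to 12. No skeletal bond is cut. Each 4-hydroxyphenyl ring of 13 is taken back to the cyclohex-2-enone ring of 12 by formally adding two hydrogen atoms. This exposes the enone needed for annulation. The forward dehydrogenation erases the ring stereocentre of each enone, so every ring epimer of 12 converges on one compound.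

12 to 9 and 10. In each cyclohexenone ring two bonds are cut: the C2=C3 double bond (aldol condensation) and the C4–C5 bond (conjugate addition). This leaves the meso dialdehyde 9 and two molecules of methyl vinyl ketone 10. The cut is made here because the ring carbonyl then lies para to the carbon bearing the side chain by connectivity alone, so only the 4-hydroxybenzyl pattern can result. The forward step has to form four C–C bonds and two rings, engage the aldehydes but not the aryl ketones, and leave C4 and C5 of 9 untouched.

9 to 8 to 6. The CH2–CH2–CHO arms of 9 come from the primary alcohols of diol 8, and these from the terminal alkenes of the diallyl diketone 6 by anti-Markovnikov hydration. An allyl group has exactly the three carbons required. An arm carrying the masked aldehyde from the start would save a step, but saturated β-branched alkyl halides of that kind react sluggishly with ketone enolates and tend to eliminate. The forward hydroboration must not reduce the ketones, and the oxidations must not enolize C2 and C3.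

6 to 3 and 4. The two bonds between the backbone carbons and the allyl CH2 groups are cut, giving the symmetric diketone 3 and two molecules of allyl bromide 4, joined through the bis-enolate 5. Both stereocentres are created here, and nothing in the substrate favours the meso arrangement. The meso isomer is therefore isolated at 6, the simplest and most robust compound that holds both centres, and material of the other configuration can be re-equilibrated with base.

3 to 1. The central C2–C3 bond of 3 is cut, which divides it into two identical halves. Each half is the methyl ketone 1, so two molecules of 1 are consumed for every molecule of 3. Oxidative dimerization of the enolate 2 of 1 forms the bond and uses the symmetry of the target directly.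

## Alternatives that were turned down

Alternative 1: The two aryl–C(=O) bonds are cut, and the ortho phenolic oxygen of each resorcinol ring is traced to a carboxyl oxygen of meso-2,3-bis(4-methoxybenzyl)succinic acid A2. In the forward key step A2 reacts with two equivalents of 3-chloro-5-methoxybenzyne A3, generated by fluoride-induced desilylation of 2-chloro-4-methoxy-6-(trimethylsilyl)phenyl triflate A4. Each carboxylate adds through oxygen to the aryne carbon remote from chlorine, the aryl anion attacks the acyl carbon, and the net insertion into the C–O bond gives the bis(ortho-hydroxyaryl ketone) A1.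
- For: the route is convergent, the 4-hydroxybenzyl rings are present from the start as robust anisyl groups, and the meso relation is fixed in a stable diacid before any ketone exists. On these points it is stronger than the chosen route.
- Against: the chlorine only steers regiochemistry and must be removed afterwards. Six methyl ethers then need Lewis-acid cleavage on the epimerizable diketone. A4 is not a catalogue compound. Protonation of the aryl anion, which gives an aryl ester, competes with acyl transfer, the more so for an α-branched acyl group with a second acidic carboxyl group nearby, and two such insertions must succeed in one molecule.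
- Comparison: the chosen route offers purchasable reagents throughout, no auxiliary atom and a neutral final deprotection.

Alternative 2: The carbonyl oxygens at C1 and C4 are traced to the O–O unit of a 1,2-dioxine. The (1E,3E)-diene A6 undergoes sensitized photo-oxygenation in the [4+2] mode across C1 and C4 to give the cis-dihydrodioxine A5. Base-induced Kornblum–DeLaMare cleavage of the O–O bond and tautomerization then bring C1 and C4 to the ketone level.
- For: the oxygen atoms come from air with a catalytic sensitizer, the conversion of peroxide to diketone is redox-neutral, and the sequence is shorter and more atom-economic than the chosen one.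
- Against: the cis relation set by the cycloaddition lies at the carbons that become carbonyls, so it is lost. The stereocentres C2 and C3 arise afterwards from two uncontrolled proton transfers, late, on a compound that still carries six methyl ethers. In A6 the 2,3-dibenzyl groups crowd the s-cis conformer. The four allylic and benzylic hydrogens beside the diene invite the ene mode of photo-oxygenation, and the electron-rich styrene units invite [2+2] cleavage.
- Comparison: the chosen route sets and purifies the meso relation early, at 6, and no later step is designed to touch C2 or C3.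

Alternative 3: Each resorcinol ring is cut across two ring C–C bonds, so that two ring carbons come from an ethynyl ketone and four from a diene. The meso bis-ynone A8 undergoes two Diels–Alder reactions with 1,1-dimethoxy-3-(trimethylsilyloxy)buta-1,3-diene A9. Elimination of one methoxy group from each adduct and silyl hydrolysis aromatize both rings to give A7.
- For: the polarization of A9 fixes methoxy ortho and hydroxyl para to the acyl group, and aromatization is spontaneous. It is as strong as the chosen route in letting ring construction dictate the substitution pattern, and stronger in needing no separate dehydrogenation.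
- Against: A8 carries its stereocentres α to ynones, which are far more acidic and more electrophilic than aryl ketones, so epimerization and conjugate addition threaten both its preparation and its use. The meso problem is only moved back to a succinic acid derivative. A9 is a moisture-sensitive ketene acetal, and the methyl ethers again call for a Lewis-acid end game.
- Comparison: the chosen route offers a much less fragile key substrate (aldehydes beside deactivated aryl ketones) and a hydrogenolytic final step.

Key step: step 5

Assumption (chemistry): ketone 1, the dibenzyl ether of 2',4'-dihydroxyacetophenone, is taken as a catalogue compound; otherwise one routine O-benzylation (BnBr, K2CO3) would precede step 1.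

## Route

Step 1
Reactants: 1 1-[2,4-bis(benzyloxy)phenyl]ethanone (two molecules per molecule of product)
Product: 3 1,4-bis[2,4-bis(benzyloxy)phenyl]butane-1,4-dione, via lithium enolate 2 (not isolated)
Conditions: LiN(iPr)2 (1.05 equiv per ketone), THF, −78 °C; then CuCl2 (1.1 equiv per ketone), DMF, −78 °C → rt
Reagents that add atoms: a second molecule of ketone 1 (1-[2,4-bis(benzyloxy)phenyl]ethanone), CC(=O)c1ccc(OCc2ccccc2)cc1OCc1ccccc1
Why: Oxidative homocoupling of a ketone lithium enolate by CuCl2 (Saegusa-type enolate dimerization): divalent copper takes one electron from each of two molecules of enolate 2, and the two α-carbons join to the symmetric 1,4-diketone, so one molecule of 3 contains the atoms of two molecules of 1 less two hydrogens. A methyl aryl ketone has a single enolizable site and no stereocentre is formed.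

Step 2
Reactants: 3 1,4-bis[2,4-bis(benzyloxy)phenyl]butane-1,4-dione; 4 allyl bromide (two molecules)
Product: 6 meso-(2R,3S)-2,3-diallyl-1,4-bis[2,4-bis(benzyloxy)phenyl]butane-1,4-dione, via dilithium bis-enolate 5 (not isolated)
Conditions: LiN(iPr)2 (2.2 equiv), THF, −78 °C; allyl bromide (3 equiv), DMPU, −78 → 0 °C; crystallization of the meso isomer (EtOAc/heptane) or chromatography
Reagents that add atoms: allyl bromide (4), C=CCBr
Why: SN2 C-alkylation of ketone enolates with an allylic bromide; two equivalents of base give the diene-diolate 5, so each α-carbon should be alkylated once. Both stereocentres arise here without reliable control, so a mixture of meso and chiral diastereomers is expected. The achiral meso isomer 6 is separated and is told from the racemate on a chiral stationary phase, where only the racemate can split into two peaks.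

Step 3
Reactants: 6 meso-2,3-diallyl-1,4-bis[2,4-bis(benzyloxy)phenyl]butane-1,4-dione
Product: 8 meso-1,4-bis[2,4-bis(benzyloxy)phenyl]-2,3-bis(3-hydroxypropyl)butane-1,4-dione, via bis(pinacol boronate) 7 (not isolated)
Conditions: pinacolborane (2.4 equiv), [Ir(cod)Cl]2 (1.5 mol%), dppm (3 mol%), CH2Cl2, rt; then NaBO3·4H2O, THF/H2O, rt
Reagents that add atoms: sodium perborate, [Na+].[Na+].O[B-]1(O)OO[B-](O)(O)OO1 (hydroxyl oxygen); pinacolborane, CC1(C)OBOC1(C)C (boryl group in 7, only hydrogen remains in 8)
Why: Iridium-catalysed anti-Markovnikov hydroboration of terminal alkenes with pinacolborane, which unlike BH3 does not reduce ketones on its own. Perborate then oxidizes the C–B bonds under near-neutral conditions that should not enolize C2 or C3.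

Step 4
Reactants: 8 meso-1,4-bis[2,4-bis(benzyloxy)phenyl]-2,3-bis(3-hydroxypropyl)butane-1,4-dione
Product: 9 meso-(4R,5S)-4,5-bis[2,4-bis(benzyloxy)benzoyl]octanedial
Conditions: Dess–Martin periodinane (2.4 equiv), CH2Cl2, 0 °C → rt
Reagents that add atoms: none
Why: Dess–Martin oxidation of primary alcohols to aldehydes, non-basic and without over-oxidation, so the α-stereocentres are not touched. The dialdehyde should be used directly in step 5.

Step 5
Reactants: 9 meso-4,5-bis[2,4-bis(benzyloxy)benzoyl]octanedial; 10 methyl vinyl ketone (two molecules)
Product: 12 meso-(2R,3S)-1,4-bis[2,4-bis(benzyloxy)phenyl]-2,3-bis[(4-oxocyclohex-2-en-1-yl)methyl]butane-1,4-dione (ring epimers unassigned), via bis-Michael adduct 11 (not isolated)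
Conditions: methyl vinyl ketone (3 equiv), pyrrolidine (0.4 equiv), AcOH (0.4 equiv), toluene, 0 °C → rt; then AcOH (2 equiv), 70 °C
Reagents that add atoms: methyl vinyl ketone (10), C=CC(C)=O
Why: Pyrrolidine converts each aldehyde of 9 into an enamine whose nucleophilic carbon (C2 and C7 of the octanedial) adds to the terminal carbon of 10, and hydrolysis gives the keto-aldehyde 11. On warming with pyrrolidinium acetate the methyl ketone of each arm, as its enamine or enol, attacks the aldehyde carbon and water is lost, so four C–C bonds and two rings form in one flask. The closest known reaction type is the secondary-amine-mediated Robinson annulation of α-unbranched aldehydes with methyl vinyl ketone (Stork enamine annulation and its catalytic variants), which gives 4-substituted cyclohex-2-enones. Each ring closes in a 6-(enolendo)-exo-trig aldol mode; the other aldol closures open to the arms of 11 would give four-membered rings. The new stereocentre at C1 of each ring is set in the Michael step by an achiral catalyst remote from the backbone, so no control is expected, and none is needed because these centres become sp2 in step 6. The step needs chemoselectivity for the aldehydes over the aryl ketones, and for intermolecular addition to 10 over the five-membered aldol of an aldehyde enamine onto the 1,6-related aryl ketone. This should be secured by the 2,4-bis(benzyloxy)benzoyl groups, which are electron-rich, ortho-substituted and α-branched and therefore poor electrophiles and poor enamine formers, and by the excess of 10. The weakly basic amine salt should not enolize C2 or C3, so the meso relation of 9 is carried into 12.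

Step 6
Reactants: 12 meso-1,4-bis[2,4-bis(benzyloxy)phenyl]-2,3-bis[(4-oxocyclohex-2-en-1-yl)methyl]butane-1,4-dione
Product: 13 meso-(2R,3S)-1,4-bis[2,4-bis(benzyloxy)phenyl]-2,3-bis(4-hydroxybenzyl)butane-1,4-dione
Conditions: Pd(OCOCF3)2 (10 mol%), 2-(dimethylamino)pyridine (20 mol%), TsOH·H2O (40 mol%), O2 (1 atm), DMSO, 80 °C
Reagents that add atoms: none
Why: Palladium-catalysed aerobic dehydrogenation of cyclohexenones to phenols: divalent palladium forms the enolate at ring C6, β-hydride elimination from C5 gives the 4H-cyclohexa-2,5-dienone, this tautomerizes to the phenol, and O2 reoxidizes zerovalent palladium. The ring stereocentres are erased, so all epimers of 12 converge on 13, and the acyclic aryl ketones, whose only α-hydrogen sits on a hindered tertiary carbon, should be palladated far more slowly. A quinone oxidant is avoided because it would abstract hydride from the para-hydroxybenzyl positions of the product.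

Step 7
Reactants: 13 meso-1,4-bis[2,4-bis(benzyloxy)phenyl]-2,3-bis(4-hydroxybenzyl)butane-1,4-dione
Product: 14 meso-(2R,3S)-1,4-bis(2,4-dihydroxyphenyl)-2,3-bis(4-hydroxybenzyl)butane-1,4-dione
Conditions: H2 (1 atm), 10% Pd/C, EtOAc/MeOH, rt
Reagents that add atoms: none
Why: Hydrogenolysis of aryl benzyl ethers over Pd/C under neutral conditions. Electron-rich ortho-oxygenated aryl ketones are reduced only slowly, as in debenzylations that deliver dihydrochalcones, and nothing enolizes C2 or C3, so the meso configuration of 13 should be retained in 14.

## Compound list

1 | 1-[2,4-bis(benzyloxy)phenyl]ethanone | CC(=O)c1ccc(OCc2ccccc2)cc1OCc1ccccc1 | starting material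
2 | lithium 1-[2,4-bis(benzyloxy)phenyl]ethenolate | C=C(O[Li])c1ccc(OCc2ccccc2)cc1OCc1ccccc1 | intermediate (not isolated)
3 | 1,4-bis[2,4-bis(benzyloxy)phenyl]butane-1,4-dione | O=C(CCC(=O)c1ccc(OCc2ccccc2)cc1OCc1ccccc1)c1ccc(OCc2ccccc2)cc1OCc1ccccc1 | intermediate
4 | allyl bromide (3-bromoprop-1-ene) | C=CCBr | starting material
5 | dilithium 1,4-bis[2,4-bis(benzyloxy)phenyl]buta-1,3-diene-1,4-diolate | [Li]OC(=CC=C(O[Li])c1ccc(OCc2ccccc2)cc1OCc1ccccc1)c1ccc(OCc2ccccc2)cc1OCc1ccccc1 | intermediate (not isolated)
6 | meso-(2R,3S)-2,3-diallyl-1,4-bis[2,4-bis(benzyloxy)phenyl]butane-1,4-dione | C=CC[C@@H](C(=O)c1ccc(OCc2ccccc2)cc1OCc1ccccc1)[C@H](CC=C)C(=O)c1ccc(OCc2ccccc2)cc1OCc1ccccc1 | intermediate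
7 | meso-1,4-bis[2,4-bis(benzyloxy)phenyl]-2,3-bis[3-(4,4,5,5-tetramethyl-1,3,2-dioxaborolan-2-yl)propyl]butane-1,4-dione | CC1(C)OB(CCC[C@@H](C(=O)c2ccc(OCc3ccccc3)cc2OCc2ccccc2)[C@H](CCCB2OC(C)(C)C(C)(C)O2)C(=O)c2ccc(OCc3ccccc3)cc2OCc2ccccc2)OC1(C)C | intermediate (not isolated)
8 | meso-(2R,3S)-1,4-bis[2,4-bis(benzyloxy)phenyl]-2,3-bis(3-hydroxypropyl)butane-1,4-dione | OCCC[C@@H](C(=O)c1ccc(OCc2ccccc2)cc1OCc1ccccc1)[C@H](CCCO)C(=O)c1ccc(OCc2ccccc2)cc1OCc1ccccc1 | intermediate
9 | meso-(4R,5S)-4,5-bis[2,4-bis(benzyloxy)benzoyl]octanedial | O=CCC[C@@H](C(=O)c1ccc(OCc2ccccc2)cc1OCc1ccccc1)[C@H](CCC=O)C(=O)c1ccc(OCc2ccccc2)cc1OCc1ccccc1 | intermediate (precursor of the key step)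
10 | methyl vinyl ketone (but-3-en-2-one) | C=CC(C)=O | starting material
11 | (4R,5S)-4,5-bis[2,4-bis(benzyloxy)benzoyl]-2,7-bis(3-oxobutyl)octanedial, C2 and C7 unassigned | CC(=O)CCC(C=O)C[C@@H](C(=O)c1ccc(OCc2ccccc2)cc1OCc1ccccc1)[C@H](CC(C=O)CCC(C)=O)C(=O)c1ccc(OCc2ccccc2)cc1OCc1ccccc1 | intermediate (not isolated)
12 | meso-(2R,3S)-1,4-bis[2,4-bis(benzyloxy)phenyl]-2,3-bis[(4-oxocyclohex-2-en-1-yl)methyl]butane-1,4-dione, ring epimers unassigned | O=C1C=CC(C[C@@H](C(=O)c2ccc(OCc3ccccc3)cc2OCc2ccccc2)[C@H](CC2C=CC(=O)CC2)C(=O)c2ccc(OCc3ccccc3)cc2OCc2ccccc2)CC1 | intermediate (product of the key step)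
13 | meso-(2R,3S)-1,4-bis[2,4-bis(benzyloxy)phenyl]-2,3-bis(4-hydroxybenzyl)butane-1,4-dione | Oc1ccc(C[C@@H](C(=O)c2ccc(OCc3ccccc3)cc2OCc2ccccc2)[C@H](Cc2ccc(O)cc2)C(=O)c2ccc(OCc3ccccc3)cc2OCc2ccccc2)cc1 | intermediate
14 | meso-(2R,3S)-1,4-bis(2,4-dihydroxyphenyl)-2,3-bis(4-hydroxybenzyl)butane-1,4-dione | O=C(c1ccc(O)cc1O)[C@@H](Cc1ccc(O)cc1)[C@@H](Cc1ccc(O)cc1)C(=O)c1ccc(O)cc1O | target

## Step count and risks

Total step count: 7. Longest linear sequence: 7 steps (1 to 14); two molecules of 1 are joined in step 1, and compounds 4 and 10 are purchased and enter directly, two molecules each.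

Step 5 (key step).
- What may go wrong: the aldehyde enamine may be diverted into intramolecular aldol addition to the aryl ketone on the far backbone carbon, closing a five-membered ring. A second molecule of 10 may add at the same α-carbon. Cyclodehydration may stop on one arm, because two independent annulations must both finish in a crowded molecule. Slow loss of the meso relation by enolization during heating is a lesser concern.
- Fallback: a stoichiometric Stork enamine annulation. Starting from 9, pyrrolidine (2.2 equiv) over molecular sieves should give the bis-enamine meso-1,4-bis[2,4-bis(benzyloxy)phenyl]-2,3-bis[(2E)-3-(pyrrolidin-1-yl)prop-2-en-1-yl]butane-1,4-dione F1. F1 is treated with 10 in an aprotic, acid-free medium, where alkylation stops after one equivalent per arm and no free aldehyde is present. Buffered hydrolysis and cyclization (AcOH/NaOAc/H2O, 60 °C) then give 11 and from it 12, where the route is rejoined.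

Step 2.
- What may go wrong: poor facial discrimination in the second alkylation, since nothing biases the enolate next to the first stereocentre, and geminal dialkylation after enolate equilibration. Both would reduce the supply of meso material.
- Fallback: the C2–C3 bond is formed last. Starting from 1, mono-allylation (LiN(iPr)2; 4) gives 1-[2,4-bis(benzyloxy)phenyl]pent-4-en-1-one F2. Oxidative homocoupling of its enolate (LiN(iPr)2; CuCl2) returns to 6 and cannot place two allyl groups on one carbon. In either variant the chiral diastereomer, rac-(2R,3R)-2,3-diallyl-1,4-bis[2,4-bis(benzyloxy)phenyl]butane-1,4-dione F3, is equilibrated with DBU through enolization of one centre, and 6 is crystallized again.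

Step 6.
- What may go wrong: once the rings are aromatic, dehydrogenation may continue at the acyclic aryl ketones toward chalcone-type enones. The second ring may convert incompletely, and the acid co-catalyst may cause partial epimerization at 80 °C.
- Fallback: starting from 12, soft enolization (TMSOTf, Et3N, CH2Cl2, 0 °C) gives the bis(silyl dienol ether) meso-1,4-bis[2,4-bis(benzyloxy)phenyl]-2,3-bis{[4-(trimethylsilyloxy)cyclohexa-2,4-dien-1-yl]methyl}butane-1,4-dione F4. Saegusa–Ito oxidation with Pd(OAc)2 in MeCN at rt gives the dienones, which tautomerize to 13. Whether the hindered backbone C–H stays untouched by the silylating conditions would have to be checked.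

Step 3.
- What may go wrong: reduction of the aryl ketones by the borane, or migration of the terminal double bond by the iridium hydride before borylation, which would lead to secondary alcohols.
- Fallback: direct aldehyde-selective (nitrite-modified) Wacker oxidation of 6 (PdCl2(PhCN)2, CuCl2·2H2O, AgNO2, O2, tBuOH/MeNO2, rt). It returns to the route at 9 in one step, bypassing 7 and 8, and makes no new compound.

Step 1.
- What may go wrong: α-chlorination of the enolate by CuCl2 and incomplete coupling, which lower the throughput of the first step.
- Fallback: a polar construction of the same bond. Starting from 1, α-bromination (PhNMe3Br3, THF) gives 2-bromo-1-[2,4-bis(benzyloxy)phenyl]ethanone F5. F5 is coupled with a second equivalent of 1 through its zinc enolate (ZnCl2, Et2NH, tBuOH, toluene, rt), returning to 3.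

Step 7.
- What may go wrong: over-reduction of an aryl ketone on the catalyst, or incomplete cleavage of the hindered ortho benzyl ethers.
- Fallback: Lewis-acid debenzylation at low temperature. Starting from 13, BCl3 with pentamethylbenzene as benzyl-cation scavenger (CH2Cl2, −78 °C) leads directly to 14 and makes no new compound.

## Further compounds

F1 | step 5 | meso-1,4-bis[2,4-bis(benzyloxy)phenyl]-2,3-bis[(2E)-3-(pyrrolidin-1-yl)prop-2-en-1-yl]butane-1,4-dione | C1CCN(C1)/C=C/C[C@@H](C(=O)c1ccc(OCc2ccccc2)cc1OCc1ccccc1)[C@H](C/C=C/N1CCCC1)C(=O)c1ccc(OCc2ccccc2)cc1OCc1ccccc1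
F2 | step 2 | 1-[2,4-bis(benzyloxy)phenyl]pent-4-en-1-one | C=CCCC(=O)c1ccc(OCc2ccccc2)cc1OCc1ccccc1
F3 | step 2 | rac-(2R,3R)-2,3-diallyl-1,4-bis[2,4-bis(benzyloxy)phenyl]butane-1,4-dione (one enantiomer drawn) | C=CC[C@@H](C(=O)c1ccc(OCc2ccccc2)cc1OCc1ccccc1)[C@@H](CC=C)C(=O)c1ccc(OCc2ccccc2)cc1OCc1ccccc1
F4 | step 6 | meso-1,4-bis[2,4-bis(benzyloxy)phenyl]-2,3-bis{[4-(trimethylsilyloxy)cyclohexa-2,4-dien-1-yl]methyl}butane-1,4-dione, ring epimers unassigned | C[Si](C)(C)OC1=CCC(C[C@@H](C(=O)c2ccc(OCc3ccccc3)cc2OCc2ccccc2)[C@H](CC2CC=C(O[Si](C)(C)C)C=C2)C(=O)c2ccc(OCc3ccccc3)cc2OCc2ccccc2)C=C1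
F0 | step 3 | none | none
F5 | step 1 | 2-bromo-1-[2,4-bis(benzyloxy)phenyl]ethanone | O=C(CBr)c1ccc(OCc2ccccc2)cc1OCc1ccccc1
F0 | step 7 | none | none
A1 | alternative 1 | meso-1,4-bis(2-chloro-6-hydroxy-4-methoxyphenyl)-2,3-bis(4-methoxybenzyl)butane-1,4-dione | O=C(c1c(O)cc(OC)cc1Cl)[C@@H](Cc1ccc(OC)cc1)[C@@H](Cc1ccc(OC)cc1)C(=O)c1c(O)cc(OC)cc1Cl
A2 | alternative 1 | meso-2,3-bis(4-methoxybenzyl)succinic acid | OC(=O)[C@@H](Cc1ccc(OC)cc1)[C@@H](Cc1ccc(OC)cc1)C(=O)O
A3 | alternative 1 | 3-chloro-5-methoxybenzyne | ClC1=CC(OC)=CC#C1
A4 | alternative 1 | 2-chloro-4-methoxy-6-(trimethylsilyl)phenyl trifluoromethanesulfonate | COc1cc(Cl)c(OS(=O)(=O)C(F)(F)F)c([Si](C)(C)C)c1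
A5 | alternative 2 | cis-3,6-bis(2,4-dimethoxyphenyl)-4,5-bis(4-methoxybenzyl)-3,6-dihydro-1,2-dioxine | COc1ccc([C@@H]2OO[C@H](c3ccc(OC)cc3OC)C(Cc3ccc(OC)cc3)=C2Cc2ccc(OC)cc2)c(OC)c1
A6 | alternative 2 | (1E,3E)-1,4-bis(2,4-dimethoxyphenyl)-2,3-bis(4-methoxybenzyl)buta-1,3-diene | COc1ccc(/C=C(Cc2ccc(OC)cc2)/C(Cc2ccc(OC)cc2)=C/c2ccc(OC)cc2OC)c(OC)c1
A7 | alternative 3 | meso-1,4-bis(4-hydroxy-2-methoxyphenyl)-2,3-bis(4-methoxybenzyl)butane-1,4-dione | O=C(c1ccc(O)cc1OC)[C@@H](Cc1ccc(OC)cc1)[C@@H](Cc1ccc(OC)cc1)C(=O)c1ccc(O)cc1OC
A8 | alternative 3 | meso-4,5-bis(4-methoxybenzyl)octa-1,7-diyne-3,6-dione | C#CC(=O)[C@@H](Cc1ccc(OC)cc1)[C@@H](Cc1ccc(OC)cc1)C(=O)C#C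
A9 | alternative 3 | 1,1-dimethoxy-3-(trimethylsilyloxy)buta-1,3-diene | C=C(O[Si](C)(C)C)C=C(OC)OC
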